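Ring A carries five substituents (C1 arylethyl, C2 and C6 p-hydroxybenzyl, C3 OH, C5 OMe; C4 is H). The first carbon of the C1 chain and the CH2 of the C2 benzyl are both benzylic to ring A, so a single ether oxygen can join them and later be cut out by hydrogenolysis. Ring A and this fused dihydrofuran are therefore made in one alkyne cyclotrimerisation: an unsymmetrical dipropargyl ether whose alkyne ends carry a pinacol boronate (future C3 OH) and a 4-benzyloxybenzyl group (C6) takes up methoxyacetylene (C4, C5), forming C1–C2, C3–C4 and C5–C6 together. Boronate oxidation and one acidic hydrogenolysis finish the target.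

Key step: step 9

Remark: the target is taken as the bibenzyl (1,2-diarylethane) 3,3'-dihydroxy-2,6-bis(p-hydroxybenzyl)-5-methoxybibenzyl encoded by its SMILES; it has no stereocentre, and the stereocentres of 2, 9, 10, 14, 18, 19 and 20 are carried as racemates or diastereomer mixtures and erased in step 11.

Step 1
Reactants: 1 4-(benzyloxy)benzaldehyde
Product: 2 1-[4-(benzyloxy)phenyl]prop-2-yn-1-ol (racemic)
Conditions: HC≡CMgBr (0.5 M in THF), THF, 0 °C → rt; aq. NH4Cl
Reagents that add atoms: ethynylmagnesium bromide, C#C[Mg]Br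
Why: 1,2-addition of an alkynyl Grignard reagent to a non-enolisable aromatic aldehyde; the carbinol centre forms racemic, which is harmless because it is removed in step 11.

Step 2
Reactants: 3 4-(benzyloxy)benzyl chloride
Product: 4 1-(benzyloxy)-4-(prop-2-yn-1-yl)benzene
Conditions: HC≡CMgBr (2 equiv), CuCl (10 mol%), THF, 50 °C
Reagents that add atoms: ethynylmagnesium bromide, C#C[Mg]Br
Why: Copper-catalysed sp–sp3 coupling of an alkynyl Grignard reagent with an activated benzylic chloride; excess reagent and moderate temperature should limit double coupling and isomerisation to the allene.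

Step 3
Reactants: 5 2-(3-hydroxyphenyl)ethanol
Product: 6 2-[3-(benzyloxy)phenyl]ethanol
Conditions: BnBr (1.05 equiv), K2CO3, acetone, reflux
Reagents that add atoms: benzyl bromide, BrCc1ccccc1
Why: Williamson etherification with a carbonate base, selective for the phenol because it is far more acidic than the primary alcohol.

Step 4
Reactants: 6 2-[3-(benzyloxy)phenyl]ethanol
Product: 7 [3-(benzyloxy)phenyl]acetaldehyde
Conditions: DMP, CH2Cl2, 0 °C → rt; crude aldehyde used at once
Reagents that add atoms: none
Why: Dess–Martin oxidation stops at the aldehyde under near-neutral conditions that the enolisable arylacetaldehyde should tolerate.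

Step 5
Reactants: 4 1-(benzyloxy)-4-(prop-2-yn-1-yl)benzene; 7 [3-(benzyloxy)phenyl]acetaldehyde
Product: 9 1-[3-(benzyloxy)phenyl]-5-[4-(benzyloxy)phenyl]pent-3-yn-2-ol (racemic), via lithium acetylide 8 (not isolated)
Conditions: n-BuLi (1.0 equiv), THF, −78 °C; then 7, −78 → −40 °C; aq. NH4Cl
Reagents that add atoms: none
Why: Acetylide addition to an aldehyde; one equivalent of base at −78 °C removes only the terminal alkyne hydrogen, and at this temperature addition should outrun enolisation of 7; the carbinol centre is racemic and is erased in step 11.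

Step 6
Reactants: 2 1-[4-(benzyloxy)phenyl]prop-2-yn-1-ol; 9 1-[3-(benzyloxy)phenyl]-5-[4-(benzyloxy)phenyl]pent-3-yn-2-ol
Product: 10 1-(benzyloxy)-4-[1-({1-[3-(benzyloxy)phenyl]-5-[4-(benzyloxy)phenyl]pent-3-yn-2-yl}oxy)prop-2-yn-1-yl]benzene (mixture of diastereomers)
Conditions: 2 (1.5 equiv), TsOH·H2O (5 mol%), MeCN, rt
Reagents that add atoms: none
Why: Brønsted acid-catalysed dehydrative propargylic substitution (SN1): only 2 ionises, to a cation stabilised by the p-alkoxyphenyl ring and the alkyne, and 9 captures it at oxygen, while the symmetrical ether of 2 re-ionises so that excess 2 should funnel 9 into 10; the new centre forms without control, which does not matter.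

Step 7
Reactants: 10 terminal dipropargyl ether; 11 2-isopropoxy-4,4,5,5-tetramethyl-1,3,2-dioxaborolane
Product: 14 2-[3-[4-(benzyloxy)phenyl]-3-({1-[3-(benzyloxy)phenyl]-5-[4-(benzyloxy)phenyl]pent-3-yn-2-yl}oxy)prop-1-yn-1-yl]-4,4,5,5-tetramethyl-1,3,2-dioxaborolane (mixture of diastereomers), via lithium acetylide 12 (not isolated), via lithium alkynylborate 13 (not isolated)
Conditions: n-BuLi (1.0 equiv), THF, −78 °C; 11, −78 °C; HCl in Et2O (1.0 equiv), −78 °C → rt; filter, concentrate, use crude
Reagents that add atoms: none
Why: Borylation of a lithium acetylide with an alkoxyboronate and collapse of the ate complex with anhydrous acid (the standard alkynyl pinacol boronate synthesis); one equivalent of base at −78 °C should touch only the terminal alkyne and not the doubly activated ether C–H.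

Step 8
Reactants: 15 chloroacetaldehyde dimethyl acetal
Product: 17 methoxyacetylene, via sodium methoxyacetylide 16 (not isolated)
Conditions: NaNH2 (3.3 equiv), liq. NH3, −33 °C; evaporate NH3; aq. NaCl, −70 °C → rt, distil into a −78 °C trap; keep as a cold solution in 1,2-dichloroethane
Reagents that add atoms: none
Why: Twofold base-induced elimination (methanol, then HCl) from an α-chloro acetal, the classical alkoxyacetylene synthesis, gives the sodium acetylide, which is protonated and distilled.

Step 9
Reactants: 14 boronate-capped dipropargyl ether; 17 methoxyacetylene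
Product: 18 2-{1-[4-(benzyloxy)phenyl]-3-[3-(benzyloxy)benzyl]-4-[4-(benzyloxy)benzyl]-5-methoxy-1,3-dihydro-2-benzofuran-7-yl}-4,4,5,5-tetramethyl-1,3,2-dioxaborolane (mixture of diastereomers)
Conditions: Cp*RuCl(cod) (10 mol%), 17 (5 equiv, added cold), 1,2-dichloroethane, sealed tube, rt → 60 °C
Reagents that add atoms: none
Why: Oxidative cyclisation of the two tethered alkynes of 14 on the divalent ruthenium fragment Cp*RuCl gives a bicyclic ruthenacyclopentadiene with carbene character at its two metal-bound carbons, which sets the C1–C2 bond and closes the five-membered ether ring by metallacycle formation across the 1,6-diyne. Formal (2+2) addition of 17 to one ruthenium–carbon bond, ring expansion and reductive elimination then form C3–C4 and C5–C6 and close ring A as the six-membered arene, the whole being a crossed (2+2+2) cyclotrimerisation. The closest known reaction type is the Cp*RuCl(cod)-catalysed cycloaddition of ether-tethered 1,6-diynes, alkynylboronates included, with terminal alkynes. No stereocentre is formed; the two centres of the tether are spectators, carried as a diastereomer mixture and removed in step 11. The step needs one selectivity, the orientation of 17: its nucleophilic unsubstituted carbon should bond to the boron-bearing carbon of the metallacycle, the more electrophilic and more congested terminus (dioxaborolane next to the aryl-bearing tether carbon), so that the methoxy carbon, held on ruthenium as an alkoxycarbene-like centre, ends beside the benzyl-bearing C6. This matches the known habit of the catalyst to place the substituted carbon of a terminal alkyne away from the larger diyne terminus, but it has not been shown for an ynol ether on a diyne capped at both ends, so the risk of the route sits here; excess 17 and the intramolecular first step should counter its homo-oligomerisation.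

Step 10
Reactants: 18 C3 boronate of the dihydroisobenzofuran
Product: 19 1-[4-(benzyloxy)phenyl]-3-[3-(benzyloxy)benzyl]-4-[4-(benzyloxy)benzyl]-5-methoxy-1,3-dihydro-2-benzofuran-7-ol (mixture of diastereomers)
Conditions: H2O2 (30% aq.), NaOH (2 M aq.), THF, 0 °C → rt
Reagents that add atoms: hydrogen peroxide, OO
Why: Oxidation of an arylboronate with basic hydrogen peroxide (aryl shift from boron to oxygen, then hydrolysis) should give the phenol at the same carbon; benzyl ethers, the cyclic ether and the methyl ether are inert.

Step 11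
Reactants: 19 phenol of the dihydroisobenzofuran
Product: 21 3,3'-dihydroxy-2,6-bis(p-hydroxybenzyl)-5-methoxybibenzyl, via ring-opened benzylic alcohol 20 (not isolated)
Conditions: H2 (4 atm), 10% Pd/C, AcOH/EtOAc, HClO4 (cat.), rt → 50 °C
Reagents that add atoms: none
Why: Catalytic hydrogenolysis should cleave the three O-benzyl ethers and the doubly benzylic (diarylmethyl) C–O bond readily, and the acid should allow the remaining ring-A benzylic alcohol 20 to be reduced (directly or via the stilbene), so the tether oxygen leaves as water and both stereocentres vanish.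

Compound list
1 | 4-(benzyloxy)benzaldehyde | O=Cc1ccc(OCc2ccccc2)cc1 | starting material
2 | 1-[4-(benzyloxy)phenyl]prop-2-yn-1-ol (racemic) | C#CC(O)c1ccc(OCc2ccccc2)cc1 | intermediate
3 | 4-(benzyloxy)benzyl chloride | ClCc1ccc(OCc2ccccc2)cc1 | starting material
4 | 1-(benzyloxy)-4-(prop-2-yn-1-yl)benzene | C#CCc1ccc(OCc2ccccc2)cc1 | intermediate
5 | 2-(3-hydroxyphenyl)ethanol | OCCc1cccc(O)c1 | starting material
6 | 2-[3-(benzyloxy)phenyl]ethanol | OCCc1cccc(OCc2ccccc2)c1 | intermediate
7 | [3-(benzyloxy)phenyl]acetaldehyde | O=CCc1cccc(OCc2ccccc2)c1 | intermediate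
8 | {3-[4-(benzyloxy)phenyl]prop-1-yn-1-yl}lithium (lithium acetylide of 4, not isolated) | [Li]C#CCc1ccc(OCc2ccccc2)cc1 | intermediate
9 | 1-[3-(benzyloxy)phenyl]-5-[4-(benzyloxy)phenyl]pent-3-yn-2-ol (racemic) | OC(Cc1cccc(OCc2ccccc2)c1)C#CCc1ccc(OCc2ccccc2)cc1 | intermediate
10 | 1-(benzyloxy)-4-[1-({1-[3-(benzyloxy)phenyl]-5-[4-(benzyloxy)phenyl]pent-3-yn-2-yl}oxy)prop-2-yn-1-yl]benzene (mixture of diastereomers) | C#CC(OC(Cc1cccc(OCc2ccccc2)c1)C#CCc1ccc(OCc2ccccc2)cc1)c1ccc(OCc2ccccc2)cc1 | intermediate
11 | 2-isopropoxy-4,4,5,5-tetramethyl-1,3,2-dioxaborolane | CC(C)OB1OC(C)(C)C(C)(C)O1 | starting material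
12 | lithium acetylide of 10 (not isolated; mixture of diastereomers) | [Li]C#CC(OC(Cc1cccc(OCc2ccccc2)c1)C#CCc1ccc(OCc2ccccc2)cc1)c1ccc(OCc2ccccc2)cc1 | intermediate
13 | lithium alkynyl(isopropoxy)(pinacolato)borate from 12 and 11 (not isolated; mixture of diastereomers) | [Li+].CC(C)O[B-]1(C#CC(OC(Cc2cccc(OCc3ccccc3)c2)C#CCc2ccc(OCc3ccccc3)cc2)c2ccc(OCc3ccccc3)cc2)OC(C)(C)C(C)(C)O1 | intermediate
14 | 2-[3-[4-(benzyloxy)phenyl]-3-({1-[3-(benzyloxy)phenyl]-5-[4-(benzyloxy)phenyl]pent-3-yn-2-yl}oxy)prop-1-yn-1-yl]-4,4,5,5-tetramethyl-1,3,2-dioxaborolane (mixture of diastereomers) | CC1(C)OB(OC1(C)C)C#CC(OC(Cc1cccc(OCc2ccccc2)c1)C#CCc1ccc(OCc2ccccc2)cc1)c1ccc(OCc2ccccc2)cc1 | intermediate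
15 | chloroacetaldehyde dimethyl acetal (2-chloro-1,1-dimethoxyethane) | COC(CCl)OC | starting material
16 | sodium methoxyacetylide (not isolated) | [Na+].[C-]#COC | intermediate
17 | methoxyacetylene | COC#C | intermediate
18 | 2-{1-[4-(benzyloxy)phenyl]-3-[3-(benzyloxy)benzyl]-4-[4-(benzyloxy)benzyl]-5-methoxy-1,3-dihydro-2-benzofuran-7-yl}-4,4,5,5-tetramethyl-1,3,2-dioxaborolane (mixture of diastereomers) | COc1cc(B2OC(C)(C)C(C)(C)O2)c2c(c1Cc1ccc(OCc3ccccc3)cc1)C(Cc1cccc(OCc3ccccc3)c1)OC2c1ccc(OCc3ccccc3)cc1 | intermediate
19 | 1-[4-(benzyloxy)phenyl]-3-[3-(benzyloxy)benzyl]-4-[4-(benzyloxy)benzyl]-5-methoxy-1,3-dihydro-2-benzofuran-7-ol (mixture of diastereomers) | COc1cc(O)c2c(c1Cc1ccc(OCc3ccccc3)cc1)C(Cc1cccc(OCc3ccccc3)c1)OC2c1ccc(OCc3ccccc3)cc1 | intermediate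
20 | 1-[3-hydroxy-2,6-bis(4-hydroxybenzyl)-5-methoxyphenyl]-2-(3-hydroxyphenyl)ethanol (racemic, not isolated) | COc1cc(O)c(Cc2ccc(O)cc2)c(C(O)Cc2cccc(O)c2)c1Cc1ccc(O)cc1 | intermediate
21 | 3,3'-dihydroxy-2,6-bis(p-hydroxybenzyl)-5-methoxybibenzyl (achiral) | COc1cc(O)c(Cc2ccc(O)cc2)c(CCc2cccc(O)c2)c1Cc1ccc(O)cc1 | target

Total step count: 11. Longest linear sequence: 8 steps (steps 3, 4, 5, 6, 7, 9, 10, 11, from 5 to 21).

Steps most likely to fail

Step 9. The orientation of 17 during its uptake may not be controlled, because the flat boronate may not outweigh the benzyl cap, or the doubly capped diyne may fail to turn over. A change of metal (RhCl(PPh3)3 or [Ir(cod)Cl]2 with dppe) would be tried first. The fallback sets out from 10 and returns at 19, and replaces the boronate by a tetrahedral, oxidisable silyl cap. Deprotonation of 10 (n-BuLi, THF, −78 °C) and quench with benzylchlorodimethylsilane should give the benzyldimethylsilyl-capped diyne F1. Cyclotrimerisation of F1 with 17 (Cp*RuCl(cod), 1,2-dichloroethane, 60 °C), now steered by a cap that is clearly the larger terminus, should give the 7-silyl dihydroisobenzofuran F2. Tamao–Fleming oxidation (TBAF, THF; then H2O2, KHCO3, MeOH) should turn the C–Si bond into the C3 phenol, which is compound 19.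

Step 6. Reversible ionisation may stop at the symmetrical ether of 2, the released water may divert 2 into Meyer–Schuster rearrangement, or the hindered secondary alcohol 9 may capture the cation too slowly. The fallback sets out from 2 and returns at 10, and uses irreversible pre-activation in place of dehydrative catalysis. Treatment of 2 with Cl3CCN and catalytic DBU (CH2Cl2, 0 °C) should give the propargylic trichloroacetimidate F3, used crude. With 9 and catalytic TMSOTf (CH2Cl2, −40 °C) it should alkylate the alcohol (acid-catalysed imidate etherification) and give 10 without water and without an excess of either alcohol.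

Step 11. The reduction may stall after the first C–O cleavage, because the remaining benzylic alcohol 20 sits between two ortho benzyl groups and may ionise slowly or reach the catalyst surface poorly. The fallback sets out from 19 and returns at 21, and uses homogeneous ionic hydrogenation before debenzylation. Et3SiH with BF3·OEt2 (CH2Cl2, 0 °C → rt) should open the diarylmethyl ether and reduce the resulting benzylic alcohol through benzylic cations, giving the tri-O-benzyl bibenzyl F4. Neutral hydrogenolysis (H2, 10% Pd/C, EtOAc/EtOH) then only has to remove three benzyl ethers, and would saturate any stilbene formed by elimination, to give 21.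

Further compounds
F1 | step 9 | benzyl{3-[4-(benzyloxy)phenyl]-3-({1-[3-(benzyloxy)phenyl]-5-[4-(benzyloxy)phenyl]pent-3-yn-2-yl}oxy)prop-1-yn-1-yl}dimethylsilane (mixture of diastereomers) | C[Si](C)(Cc1ccccc1)C#CC(OC(Cc1cccc(OCc2ccccc2)c1)C#CCc1ccc(OCc2ccccc2)cc1)c1ccc(OCc2ccccc2)cc1
F2 | step 9 | benzyl{1-[4-(benzyloxy)phenyl]-3-[3-(benzyloxy)benzyl]-4-[4-(benzyloxy)benzyl]-5-methoxy-1,3-dihydro-2-benzofuran-7-yl}dimethylsilane (mixture of diastereomers) | COc1cc([Si](C)(C)Cc2ccccc2)c2c(c1Cc1ccc(OCc3ccccc3)cc1)C(Cc1cccc(OCc3ccccc3)c1)OC2c1ccc(OCc3ccccc3)cc1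
F3 | step 6 | 1-[4-(benzyloxy)phenyl]prop-2-yn-1-yl 2,2,2-trichloroacetimidate (racemic) | N=C(OC(C#C)c1ccc(OCc2ccccc2)cc1)C(Cl)(Cl)Cl
F4 | step 11 | 2,4-bis[4-(benzyloxy)benzyl]-3-{2-[3-(benzyloxy)phenyl]ethyl}-5-methoxyphenol | COc1cc(O)c(Cc2ccc(OCc3ccccc3)cc2)c(CCc2cccc(OCc3ccccc3)c2)c1Cc1ccc(OCc3ccccc3)cc1
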